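The oxirane carbons C2' and C3' (side chain numbered from the OCH2 carbon C1' on O7 of the coumarin ring system) are read as a former E-trisubstituted C2'=C3' olefin, the imprint of syn methylmetalation of a terminal alkyne. One operation therefore unites three components. Trimethylaluminium places the C3' methyl group on a skipped enyne that already holds the E-C5'=C6' olefin and the silyl-protected C7' carbinol. The alkenylalane so formed is alkylated at C2' by the chloromethyl ether of isofraxidin, which creates the C1'–C2' bond with the aryl ether already in place. Reagent-controlled epoxidation of that olefin then sets both stereocentres.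

Key step: step 6

Remark: the target SMILES corresponds to the (2'R,3'R)-trans-oxirane with an E-C5'=C6' olefin. The enyne is built carbinol-first, so no base-sensitive skipped enyne ester is handled before the key step.

Step 1
Reactants: 1 2-methylbut-3-en-2-ol; 2 (Z)-1,4-dichlorobut-2-ene
Product: 3 (E)-5-chloro-2-methylpent-3-en-2-ol
Conditions: second-generation Hoveyda–Grubbs catalyst [RuCl2(H2IMes)(=CH-C6H4-2-OiPr), 2 mol%], 1 in excess, CH2Cl2, 40 °C
Reagents that add atoms: none
Why: Olefin cross-metathesis in which the reactive allylic dichloride 2 exchanges alkylidenes with the slowly homodimerising tertiary allylic alcohol 1, both halves of 2 being used, and the bulk of the carbinol carbon should make the E isomer the only significant product.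

Step 2
Reactants: 3 (E)-5-chloro-2-methylpent-3-en-2-ol
Product: 4 (E)-[(5-chloro-2-methylpent-3-en-2-yl)oxy]triethylsilane
Conditions: Et3SiOTf, 2,6-lutidine, CH2Cl2, −78 → 0 °C
Reagents that add atoms: triethylsilyl trifluoromethanesulfonate, CC[Si](CC)(CC)OS(=O)(=O)C(F)(F)F
Why: Silylation of a hindered tertiary alcohol with a silyl triflate and a non-nucleophilic base is standard, and the primary allylic chloride is inert to both.

Step 3
Reactants: 4 (E)-[(5-chloro-2-methylpent-3-en-2-yl)oxy]triethylsilane; 5 ethynylmagnesium bromide
Product: 6 (E)-triethyl[(2-methylhept-3-en-6-yn-2-yl)oxy]silane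
Conditions: HC≡CMgBr (2.5 equiv, 0.5 M in THF), CuCl (10 mol%), THF, 0 → 50 °C
Reagents that add atoms: none
Why: Copper-catalysed allyl–alkynyl Grignard coupling in which chloride should be displaced at the primary carbon because the other allyl terminus is blocked by the adjacent quaternary silyloxy carbon, the E geometry being retained and the excess acetylide keeping the product alkyne from a second allylation.

Step 4
Reactants: 7 isofraxidin (7-hydroxy-6,8-dimethoxy-2H-chromen-2-one); 8 chloromethyl methyl sulfide
Product: 10 6,8-dimethoxy-7-[(methylsulfanyl)methoxy]-2H-chromen-2-one, via sodium isofraxidinate 9 (not isolated)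
Conditions: NaH (1.1 equiv), DMF, 0 °C; then MeSCH2Cl (1.3 equiv), NaI (0.1 equiv), 0 °C → rt
Reagents that add atoms: none
Why: Williamson etherification of the acidic coumarin phenol, deprotonated irreversibly by NaH, with the α-thio chloride (accelerated by iodide exchange) is the usual way to aryl methylthiomethyl ethers.

Step 5
Reactants: 10 6,8-dimethoxy-7-[(methylsulfanyl)methoxy]-2H-chromen-2-one
Product: 11 7-(chloromethoxy)-6,8-dimethoxy-2H-chromen-2-one
Conditions: SO2Cl2 (1.0 equiv), CH2Cl2, −78 → 0 °C; volatiles removed in vacuo, crude 11 used at once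
Reagents that add atoms: sulfuryl chloride, O=S(=O)(Cl)Cl
Why: Chlorinolysis of the O,S-acetal, in which sulfur (by far the most nucleophilic site) is chlorinated to a chlorosulfonium ion that fragments to MeSCl and the aryloxymethyl cation–chloride pair, is the established conversion of aryl methylthiomethyl ethers into aryl chloromethyl ethers.

Step 6
Reactants: 6 (E)-triethyl[(2-methylhept-3-en-6-yn-2-yl)oxy]silane; 12 trimethylaluminium; 11 7-(chloromethoxy)-6,8-dimethoxy-2H-chromen-2-one
Product: 14 6,8-dimethoxy-7-{[(2E,5E)-3,7-dimethyl-7-[(triethylsilyl)oxy]octa-2,5-dien-1-yl]oxy}-2H-chromen-2-one, via alkenyldimethylalane 13 (not isolated)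
Conditions: Me3Al (2.0 equiv), Cp2ZrCl2 (0.25 equiv), ClCH2CH2Cl, 0 °C → rt; excess Me3Al and solvent removed in vacuo; then 11 (0.7 equiv), CH2Cl2, −30 → 0 °C; cold aq. potassium sodium tartrate
Reagents that add atoms: none
Why: Cp2ZrCl2 and Me3Al form a Zr–Al bimetallic methylating species that adds CH3 and metal syn across the terminal C≡C of 6, methyl to the internal carbon (future C3') and aluminium to the terminal carbon (future C2'), so that Al and CH3 are cis in alane 13. After the free Me3Al is pumped off, the sp2 C–Al bond of 13 attacks the CH2 of 11, which aluminium activates by chloride abstraction as an aryloxymethyl oxocarbenium ion pair, and substitution at the alkenyl carbon occurs with retention, giving the C1'–C2' bond and the (2E) olefin. The closest known reaction type is the Negishi zirconium-catalysed methylalumination of terminal alkynes followed by direct alkylation of the alkenylalane with chloromethyl methyl ether, the aryl chloromethyl ether being a less easily ionised member of the same class. No ring is closed and no stereocentre is formed; only olefin geometry is fixed, by the syn addition and the retentive transfer. The step needs alkyne-over-alkene carbometalation (the isolated C5'=C6' olefin is inert), alkenyl-over-methyl transfer (secured by removing Me3Al and by the greater nucleophilicity of the alkenyl–Al bond) and attack at the oxocarbenium carbon in preference to the lactone (secured by low temperature and the much higher electrophilicity of 11). The tertiary allylic silyl ether is shielded from aluminium by the triethylsilyl group and the two methyl groups, which should suppress its ionisation.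

Step 7
Reactants: 14 6,8-dimethoxy-7-{[(2E,5E)-3,7-dimethyl-7-[(triethylsilyl)oxy]octa-2,5-dien-1-yl]oxy}-2H-chromen-2-one
Product: 15 6,8-dimethoxy-7-{[(2R,3R)-3-methyl-3-[(E)-4-methyl-4-[(triethylsilyl)oxy]pent-2-en-1-yl]oxiran-2-yl]methoxy}-2H-chromen-2-one
Conditions: D-fructose-derived Shi ketone (1,2:4,5-di-O-isopropylidene-β-D-erythro-2,3-hexodiulo-2,6-pyranose, 0.3 equiv), KHSO5 (as 2KHSO5·KHSO4·K2SO4), K2CO3, Bu4NHSO4 (cat.), MeCN–CH2(OMe)2–aq. Na2B4O7 buffer with disodium ethylenediaminetetraacetate (pH about 10.5), −10 → 0 °C
Reagents that add atoms: potassium peroxymonosulfate, [K+].[O-]S(=O)(=O)OO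
Why: Shi asymmetric epoxidation, in which the chiral dioxirane from the D-fructose-derived ketone transfers oxygen through a spiro transition state to the face of the E-trisubstituted C2'=C3' olefin that gives the (2'R,3'R) oxirane (the sense established for E-trisubstituted olefins of this pattern), and the electron-richer trisubstituted olefin should react well before the hindered C5'=C6' olefin or the electron-poor pyranone C3=C4 bond.

Step 8
Reactants: 15 6,8-dimethoxy-7-{[(2R,3R)-3-methyl-3-[(E)-4-methyl-4-[(triethylsilyl)oxy]pent-2-en-1-yl]oxiran-2-yl]methoxy}-2H-chromen-2-one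
Product: 16 7-{[(2R,3R)-3-[(E)-4-hydroxy-4-methylpent-2-en-1-yl]-3-methyloxiran-2-yl]methoxy}-6,8-dimethoxy-2H-chromen-2-one (CNP0325711.2)
Conditions: Bu4NF (1.2 equiv), THF, 0 °C → rt; aq. NH4Cl
Reagents that add atoms: none
Why: Fluoride-induced desilylation driven by the strong Si–F bond leaves the lactone and the oxirane untouched, and the liberated tertiary alkoxide cannot open the epoxide because the E-C5'=C6' olefin keeps it from reaching C2' or C3'.

Compound list
1 | 2-methylbut-3-en-2-ol | C=CC(C)(C)O | starting material
2 | (Z)-1,4-dichlorobut-2-ene | ClC/C=C\CCl | starting material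
3 | (E)-5-chloro-2-methylpent-3-en-2-ol | CC(C)(O)/C=C/CCl | intermediate
4 | (E)-[(5-chloro-2-methylpent-3-en-2-yl)oxy]triethylsilane | CC[Si](CC)(CC)OC(C)(C)/C=C/CCl | intermediate
5 | ethynylmagnesium bromide | C#C[Mg]Br | starting material
6 | (E)-triethyl[(2-methylhept-3-en-6-yn-2-yl)oxy]silane | C#CC/C=C/C(C)(C)O[Si](CC)(CC)CC | intermediate
7 | isofraxidin (7-hydroxy-6,8-dimethoxy-2H-chromen-2-one) | COc1cc2ccc(=O)oc2c(OC)c1O | starting material
8 | chloromethyl methyl sulfide | CSCCl | starting material
9 | sodium isofraxidinate (sodium 6,8-dimethoxy-2-oxo-2H-chromen-7-olate) | COc1cc2ccc(=O)oc2c(OC)c1[O-].[Na+] | intermediate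
10 | 6,8-dimethoxy-7-[(methylsulfanyl)methoxy]-2H-chromen-2-one | COc1cc2ccc(=O)oc2c(OC)c1OCSC | intermediate
11 | 7-(chloromethoxy)-6,8-dimethoxy-2H-chromen-2-one | COc1cc2ccc(=O)oc2c(OC)c1OCCl | intermediate
12 | trimethylaluminium | C[Al](C)C | starting material
13 | [(1E,4E)-2,6-dimethyl-6-[(triethylsilyl)oxy]hepta-1,4-dien-1-yl]dimethylalane | C[Al](C)/C=C(\C)C/C=C/C(C)(C)O[Si](CC)(CC)CC | intermediate
14 | 6,8-dimethoxy-7-{[(2E,5E)-3,7-dimethyl-7-[(triethylsilyl)oxy]octa-2,5-dien-1-yl]oxy}-2H-chromen-2-one | COc1cc2ccc(=O)oc2c(OC)c1OC/C=C(\C)C/C=C/C(C)(C)O[Si](CC)(CC)CC | intermediate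
15 | 6,8-dimethoxy-7-{[(2R,3R)-3-methyl-3-[(E)-4-methyl-4-[(triethylsilyl)oxy]pent-2-en-1-yl]oxiran-2-yl]methoxy}-2H-chromen-2-one | COc1cc2ccc(=O)oc2c(OC)c1OC[C@H]1O[C@]1(C)C/C=C/C(C)(C)O[Si](CC)(CC)CC | intermediate
16 | 7-{[(2R,3R)-3-[(E)-4-hydroxy-4-methylpent-2-en-1-yl]-3-methyloxiran-2-yl]methoxy}-6,8-dimethoxy-2H-chromen-2-one | COc1cc2ccc(=O)oc2c(OC)c1OC[C@H]1O[C@]1(C)C/C=C/C(C)(C)O | target

Total step count: 8. Longest linear sequence: 6 steps (1, 2, 3, 6, 7, 8); the coumarin branch (steps 4 and 5) joins at step 6.

Steps most likely to fail

1. Step 6. What may go wrong: transfer of a methyl group in place of the alkenyl group to the chloromethyl ether; Lewis-acid ionisation of the tertiary allylic silyl ether or of the newly formed allylic aryl ether by the chloroalane that is released; addition of organoaluminium species to the lactone carbonyl. Fallback: setting out from 6, the same methylalumination gives 13, which is converted with n-BuLi into lithium butyl[(1E,4E)-2,6-dimethyl-6-[(triethylsilyl)oxy]hepta-1,4-dien-1-yl]dimethylalanate F1 and hydroxymethylated with paraformaldehyde, the established route to (E)-3-methylalk-2-en-1-ols, to give (2E,5E)-3,7-dimethyl-7-[(triethylsilyl)oxy]octa-2,5-dien-1-ol F2. Mitsunobu etherification of F2 with isofraxidin 7 (PPh3, diisopropyl azodicarboxylate, THF, 0 °C → rt) forms the O7–C1' bond instead and comes back to the route at 14.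

2. Step 7. What may go wrong: incomplete discrimination between the two faces of C2'=C3' (an allylic aryloxy group is an unusual neighbour for the spiro transition state), further oxidation at C5'=C6', and slow hydrolytic opening of the lactone in the basic buffer. Fallback: setting out from 6 by way of F2 (made as in the fallback for step 6), a Sharpless asymmetric epoxidation with Ti(OiPr)4, D-(−)-diethyl tartrate and t-BuOOH (4 Å molecular sieves, CH2Cl2, −20 °C) is directed by the allylic hydroxyl, so it is confined to C2'=C3'. It should give {(2R,3R)-3-methyl-3-[(E)-4-methyl-4-[(triethylsilyl)oxy]pent-2-en-1-yl]oxiran-2-yl}methanol F3. Mitsunobu etherification of F3 with 7 (PPh3, diisopropyl azodicarboxylate, THF) does not touch either stereocentre and comes back to the route at 15.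

3. Step 3. What may go wrong: attack at the other allyl terminus, a second allylation of the product acetylide, and base-induced isomerisation of the skipped enyne to an allene. Fallback: setting out from 4, a Stille coupling with tributyl(ethynyl)stannane (Pd(PPh3)4, THF, 50 °C) runs under neutral conditions through a π-allylpalladium intermediate that has no β-hydrogen on its quaternary side and couples at the unhindered terminus. It comes back to the route at 6 and makes no new compound.

Further compounds
F1 | step 6 | lithium butyl[(1E,4E)-2,6-dimethyl-6-[(triethylsilyl)oxy]hepta-1,4-dien-1-yl]dimethylalanate | [Li+].CCCC[Al-](C)(C)/C=C(\C)C/C=C/C(C)(C)O[Si](CC)(CC)CC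
F2 | step 6 | (2E,5E)-3,7-dimethyl-7-[(triethylsilyl)oxy]octa-2,5-dien-1-ol | OC/C=C(\C)C/C=C/C(C)(C)O[Si](CC)(CC)CC
F3 | step 7 | {(2R,3R)-3-methyl-3-[(E)-4-methyl-4-[(triethylsilyl)oxy]pent-2-en-1-yl]oxiran-2-yl}methanol | OC[C@H]1O[C@]1(C)C/C=C/C(C)(C)O[Si](CC)(CC)CC
F0 | step 3 | none | none
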